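**Plan**

- Ring A is a 1-acyl-2-hydroxy-4-methoxy-5-aryloxybenzene. Its carbons C2'–C5', with their three oxygens, match a silyl ketene acetal diene bearing a 3-methoxy and a 4-aryloxy group; C1' and C6' match the two sp carbons of a terminal ynone.
- Retrosynthesis: first cut the Cα=Cβ bond of the chalcone on ring A' (aldol condensation), then C1'–C2' and C5'–C6' of ring A (Diels–Alder reaction with aromatisation), then the CH2–O bond between the butenoate chain and the 4-oxygen of resacetophenone, and the C–C bonds of the enynone.
- Forward: the aryl enynone is made in four steps from 4-hydroxybenzaldehyde and the diene in three steps from 2,4-dihydroxyacetophenone. The cycloaddition builds ring A, the only ring made (ring A' and both 4-hydroxyphenyl rings are bought); one condensation and one deprotection finish the synthesis.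
- Stereochemistry: there are no stereocentres. One (E)-enone comes from a stabilised Wittig ylide and is carried through; the other comes from the thermodynamically controlled aldol dehydration.

Key step: step 8

Assumption: γ-deprotonation is taken to give the diene with the aryloxy group on the outer side of the s-cis conformer (3Z). The ketene acetal geometry does not matter because that carbon becomes aromatic C2'.

**Route**

Step 1
Reactants: 1 4-hydroxybenzaldehyde
Product: 2 4-(methoxymethoxy)benzaldehyde
Conditions: MOMCl, K2CO3, acetone, 0 °C → rt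
Reagents that add atoms: chloromethyl methyl ether (MOMCl), COCCl
Why: Williamson-type O-alkylation of the phenoxide by the very reactive α-chloro ether should give the MOM acetal, which is stable to every basic and organometallic step that follows.

Step 2
Reactants: 2 4-(methoxymethoxy)benzaldehyde; 3 (triphenylphosphoranylidene)acetaldehyde
Product: 4 (E)-3-[4-(methoxymethoxy)phenyl]prop-2-enal
Conditions: toluene, 80 °C
Reagents that add atoms: none
Why: Wittig olefination with the stabilised formylmethylene ylide is expected to give the (E)-enal, and a near-stoichiometric amount of ylide limits a second homologation.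

Step 3
Reactants: 4 (E)-3-[4-(methoxymethoxy)phenyl]prop-2-enal; 5 ethynylmagnesium bromide
Product: 6 rac-(E)-1-[4-(methoxymethoxy)phenyl]pent-1-en-4-yn-3-ol
Conditions: HC≡CMgBr, THF, 0 °C; sat. aq. NH4Cl
Reagents that add atoms: none
Why: Grignard 1,2-addition to the enal carbonyl should give the secondary alcohol as a racemate, and its stereocentre is removed in the next step.

Step 4
Reactants: 6 rac-(E)-1-[4-(methoxymethoxy)phenyl]pent-1-en-4-yn-3-ol
Product: 7 (E)-1-[4-(methoxymethoxy)phenyl]pent-1-en-4-yn-3-one
Conditions: MnO2 (activated, excess), CH2Cl2, rt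
Reagents that add atoms: none
Why: MnO2 oxidation is selective for an alcohol that is both allylic and propargylic and is neutral enough for the MOM ether and the sensitive cross-conjugated enynone.

Step 5
Reactants: 8 2,4-dihydroxyacetophenone; 9 methyl (E)-4-chloro-3-methoxybut-2-enoate
Product: 10 methyl (E)-4-(4-acetyl-3-hydroxyphenoxy)-3-methoxybut-2-enoate
Conditions: K2CO3 (1.1 equiv), KI (cat.), acetone, reflux
Reagents that add atoms: none
Why: Williamson ether synthesis by SN2 at the primary allylic-type chloride (iodide catalysis) should occur only at the 4-OH, because the 2-OH is held in a hydrogen bond to the acetyl group and is far less nucleophilic.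

Step 6
Reactants: 10 methyl (E)-4-(4-acetyl-3-hydroxyphenoxy)-3-methoxybut-2-enoate
Product: 11 methyl (E)-4-[4-acetyl-3-(methoxymethoxy)phenoxy]-3-methoxybut-2-enoate
Conditions: NaH (1.1 equiv), DMF, 0 °C; MOMCl, 0 °C → rt
Reagents that add atoms: chloromethyl methyl ether (MOMCl), COCCl
Why: O-alkylation of the sodium phenoxide, formed selectively because the chelated phenol is by far the most acidic site, should give the MOM acetal that removes the only acidic O–H before the amide base is used.

Step 7
Reactants: 11 methyl (E)-4-[4-acetyl-3-(methoxymethoxy)phenoxy]-3-methoxybut-2-enoate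
Product: 12 (1Z,3Z)-1,3-dimethoxy-4-{3-(methoxymethoxy)-4-[1-(trimethylsilyloxy)ethenyl]phenoxy}-1-(trimethylsilyloxy)buta-1,3-diene
Conditions: LiN(iPr)2 (2.3 equiv), Me3SiCl (2.6 equiv, present from the start), THF, −78 °C; pentane, filtration, concentration; used crude
Reagents that add atoms: chlorotrimethylsilane, C[Si](C)(C)Cl
Why: Double enolisation with O-silylation (kinetic deprotonation of the acetyl methyl group and vinylogous γ-deprotonation of the β-methoxy enoate, the standard entry to Brassard-type dienes from 3-methoxycrotonates) should give the bis-silyl compound, with in situ trapping keeping the enolates from condensing with carbonyl groups.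

Step 8
Reactants: 12 (1Z,3Z)-1,3-dimethoxy-4-{3-(methoxymethoxy)-4-[1-(trimethylsilyloxy)ethenyl]phenoxy}-1-(trimethylsilyloxy)buta-1,3-diene; 7 (E)-1-[4-(methoxymethoxy)phenyl]pent-1-en-4-yn-3-one
Product: 15 (E)-1-{5-[4-acetyl-3-(methoxymethoxy)phenoxy]-2-hydroxy-4-methoxyphenyl}-3-[4-(methoxymethoxy)phenyl]prop-2-en-1-one, via cyclohexa-1,4-diene cycloadduct 13 (not isolated), via bis-silylated arene 14 (not isolated)
Conditions: 12 (1.3 equiv), toluene, 0 °C → rt, then 50 °C if needed; 0.5 M aq. HCl, THF, 0 °C
Reagents that add atoms: none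
Why: The diene is a Brassard-type 1,1,3-trioxygenated silyl ketene acetal, and the reaction is its known normal-demand Diels–Alder addition to an alkynyl ketone followed by aromatisation through loss of methanol, here with one further (aryloxy) substituent at C4 of the diene. Ring A closes as a six-membered carbocycle by intermolecular (4+2) cycloaddition, most likely asynchronous: the nucleophilic diene terminus C4 (future C5') attacks the unsubstituted β-carbon of the ynone (future C6'), and the ketene acetal carbon (future C2') then bonds to the α-carbon (future C1'). The three donor oxygens at C1 and C3 place the largest HOMO coefficient on C4 and outweigh the weaker aryloxy donor, which fixes the regiochemistry with the acyl group next to the oxygenated C2'. The mixed ketal of cycloadduct 13 ionises and methanol leaves together with the doubly allylic hydrogen at C5' to give aryl silyl ether 14; because C2' carries no hydrogen the aryloxy group cannot be eliminated, and the two sp3 centres of 13 are transient, so no stereocentre needs control. Chemoselectivity rests on the terminal ynone being a much better and less hindered dienophile than the β-aryl enone alkene, whose (E)-geometry is left untouched. Brief dilute acid at 0 °C then hydrolyses both Si–O bonds to free the chelated 2'-OH and the acetyl group while the MOM acetals stay intact.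

Step 9
Reactants: 15 (E)-1-{5-[4-acetyl-3-(methoxymethoxy)phenoxy]-2-hydroxy-4-methoxyphenyl}-3-[4-(methoxymethoxy)phenyl]prop-2-en-1-one; 2 4-(methoxymethoxy)benzaldehyde
Product: 16 (E)-1-{2-hydroxy-4-methoxy-5-[3-(methoxymethoxy)-4-{(E)-3-[4-(methoxymethoxy)phenyl]prop-2-enoyl}phenoxy]phenyl}-3-[4-(methoxymethoxy)phenyl]prop-2-en-1-one
Conditions: KOH (excess), EtOH–H2O, rt; cold dilute HCl to pH 5
Reagents that add atoms: none
Why: Claisen–Schmidt condensation of the remaining acetyl group should give the second (E)-enone by E1cB dehydration under thermodynamic control, and any retro-aldol of the existing chalcone is harmless because it would release the same aldehyde 2, which is present in excess.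

Step 10
Reactants: 16 (E)-1-{2-hydroxy-4-methoxy-5-[3-(methoxymethoxy)-4-{(E)-3-[4-(methoxymethoxy)phenyl]prop-2-enoyl}phenoxy]phenyl}-3-[4-(methoxymethoxy)phenyl]prop-2-en-1-one
Product: 17 (E)-1-{2-hydroxy-5-[3-hydroxy-4-{(E)-3-(4-hydroxyphenyl)prop-2-enoyl}phenoxy]-4-methoxyphenyl}-3-(4-hydroxyphenyl)prop-2-en-1-one
Conditions: HCl (1.25 M in MeOH), THF, 45 °C
Reagents that add atoms: none
Why: Acid-catalysed transacetalisation to methanol should cleave all three aryl MOM ethers, and the two 2'-hydroxychalcone units lack a 6'-OH and therefore cyclise only slowly under these conditions.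

**Compound list**

1 | 4-hydroxybenzaldehyde | O=Cc1ccc(O)cc1 | starting material
2 | 4-(methoxymethoxy)benzaldehyde | COCOc1ccc(C=O)cc1 | intermediate
3 | (triphenylphosphoranylidene)acetaldehyde | O=CC=P(c1ccccc1)(c1ccccc1)c1ccccc1 | starting material
4 | (E)-3-[4-(methoxymethoxy)phenyl]prop-2-enal | COCOc1ccc(/C=C/C=O)cc1 | intermediate
5 | ethynylmagnesium bromide | C#C[Mg]Br | starting material
6 | rac-(E)-1-[4-(methoxymethoxy)phenyl]pent-1-en-4-yn-3-ol | C#CC(O)/C=C/c1ccc(OCOC)cc1 | intermediate
7 | (E)-1-[4-(methoxymethoxy)phenyl]pent-1-en-4-yn-3-one | C#CC(=O)/C=C/c1ccc(OCOC)cc1 | intermediate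
8 | 2,4-dihydroxyacetophenone | CC(=O)c1ccc(O)cc1O | starting material
9 | methyl (E)-4-chloro-3-methoxybut-2-enoate | COC(=O)/C=C(/OC)CCl | starting material
10 | methyl (E)-4-(4-acetyl-3-hydroxyphenoxy)-3-methoxybut-2-enoate | COC(=O)/C=C(/OC)COc1ccc(C(C)=O)c(O)c1 | intermediate
11 | methyl (E)-4-[4-acetyl-3-(methoxymethoxy)phenoxy]-3-methoxybut-2-enoate | COC(=O)/C=C(/OC)COc1ccc(C(C)=O)c(OCOC)c1 | intermediate
12 | (1Z,3Z)-1,3-dimethoxy-4-{3-(methoxymethoxy)-4-[1-(trimethylsilyloxy)ethenyl]phenoxy}-1-(trimethylsilyloxy)buta-1,3-diene | CO/C(O[Si](C)(C)C)=C/C(OC)=C/Oc1ccc(C(=C)O[Si](C)(C)C)c(OCOC)c1 | intermediate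
13 | (E)-1-[4,6-dimethoxy-3-{3-(methoxymethoxy)-4-[1-(trimethylsilyloxy)ethenyl]phenoxy}-6-(trimethylsilyloxy)cyclohexa-1,4-dien-1-yl]-3-[4-(methoxymethoxy)phenyl]prop-2-en-1-one (cycloadduct, mixture of stereoisomers) | COC1=CC(OC)(O[Si](C)(C)C)C(C(=O)/C=C/c2ccc(OCOC)cc2)=CC1Oc1ccc(C(=C)O[Si](C)(C)C)c(OCOC)c1 | intermediate
14 | (E)-1-[4-methoxy-5-{3-(methoxymethoxy)-4-[1-(trimethylsilyloxy)ethenyl]phenoxy}-2-(trimethylsilyloxy)phenyl]-3-[4-(methoxymethoxy)phenyl]prop-2-en-1-one | COc1cc(O[Si](C)(C)C)c(C(=O)/C=C/c2ccc(OCOC)cc2)cc1Oc1ccc(C(=C)O[Si](C)(C)C)c(OCOC)c1 | intermediate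
15 | (E)-1-{5-[4-acetyl-3-(methoxymethoxy)phenoxy]-2-hydroxy-4-methoxyphenyl}-3-[4-(methoxymethoxy)phenyl]prop-2-en-1-one | COc1cc(O)c(C(=O)/C=C/c2ccc(OCOC)cc2)cc1Oc1ccc(C(C)=O)c(OCOC)c1 | intermediate
16 | (E)-1-{2-hydroxy-4-methoxy-5-[3-(methoxymethoxy)-4-{(E)-3-[4-(methoxymethoxy)phenyl]prop-2-enoyl}phenoxy]phenyl}-3-[4-(methoxymethoxy)phenyl]prop-2-en-1-one | COc1cc(O)c(C(=O)/C=C/c2ccc(OCOC)cc2)cc1Oc1ccc(C(=O)/C=C/c2ccc(OCOC)cc2)c(OCOC)c1 | intermediate
17 | (E)-1-{2-hydroxy-5-[3-hydroxy-4-{(E)-3-(4-hydroxyphenyl)prop-2-enoyl}phenoxy]-4-methoxyphenyl}-3-(4-hydroxyphenyl)prop-2-en-1-one | COc1cc(O)c(C(=O)/C=C/c2ccc(O)cc2)cc1Oc1ccc(C(=O)/C=C/c2ccc(O)cc2)c(O)c1 | target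

**Step count and risks**

Total: 10 steps. Longest linear sequence: 7 steps (steps 1, 2, 3, 4, 8, 9, 10).

Steps most likely to fail:

1. Step 8. The diene may be protodesilylated by the methanol released on aromatisation before it has reacted. The cross-conjugated enynone may also be consumed by oligomerisation or by addition at its styryl alkene faster than the alkyne undergoes cycloaddition. The fallback moves both chalcone condensations behind the ring construction and uses a smaller dienophile with no competing alkene. It sets out from 12, which would be heated with commercial but-3-yn-2-one (CC(=O)C#C) in toluene. This should give the cyclohexa-1,4-diene cycloadduct F1 and, after loss of methanol, the bis-silylated arene F2, neither isolated. The same cold dilute acid work-up would then give 1-{5-[4-acetyl-3-(methoxymethoxy)phenoxy]-2-hydroxy-4-methoxyphenyl}ethanone F3. A twofold Claisen–Schmidt condensation of F3 with 2 (2.5 equiv, KOH, EtOH–H2O, rt) would return to the route at 16.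

2. Step 7. The lithium enolate of the acetyl group may condense with ester or ketone groups before it is silylated, γ-deprotonation may be incomplete, or the C3=C4 bond may form with the aryloxy group on the inner side, which would block the cycloaddition. The fallback separates the two enolisations and avoids the lithium ketone enolate. It sets out from 11, which would be converted by soft enolisation (Me3SiOTf, Et3N, CH2Cl2, 0 °C) into methyl (E)-3-methoxy-4-{3-(methoxymethoxy)-4-[1-(trimethylsilyloxy)ethenyl]phenoxy}but-2-enoate F4. A single γ-deprotonation of F4 (LiN(iPr)2, 1.1 equiv, Me3SiCl, THF, −78 °C) would return to the route at 12.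

3. Step 10. While the three acetals are cleaved, acid may promote oxa-Michael ring closure of the 2'-hydroxychalcone units to flavanones. The fallback reverses the cyclisation instead of trying to avoid it. It sets out from 16, whose MOM cleavage would be driven to completion regardless of ring closure. At the extreme this gives the bis-flavanone 2-(4-hydroxyphenyl)-6-{[2-(4-hydroxyphenyl)-4-oxochroman-7-yl]oxy}-7-methoxychroman-4-one F5. The crude material would then be stirred with KOH in aqueous EtOH under argon, so that both dihydropyranone rings reopen by E1cB retro-oxa-Michael elimination to the chalcone phenolates. Cold acidification to pH 5 would return to the route at 17.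

**Further compounds**

F1 | step 8 | 1-[4,6-dimethoxy-3-{3-(methoxymethoxy)-4-[1-(trimethylsilyloxy)ethenyl]phenoxy}-6-(trimethylsilyloxy)cyclohexa-1,4-dien-1-yl]ethanone (not isolated) | COC1=CC(OC)(O[Si](C)(C)C)C(C(C)=O)=CC1Oc1ccc(C(=C)O[Si](C)(C)C)c(OCOC)c1
F2 | step 8 | 1-[4-methoxy-5-{3-(methoxymethoxy)-4-[1-(trimethylsilyloxy)ethenyl]phenoxy}-2-(trimethylsilyloxy)phenyl]ethanone (not isolated) | COc1cc(O[Si](C)(C)C)c(C(C)=O)cc1Oc1ccc(C(=C)O[Si](C)(C)C)c(OCOC)c1
F3 | step 8 | 1-{5-[4-acetyl-3-(methoxymethoxy)phenoxy]-2-hydroxy-4-methoxyphenyl}ethanone | COc1cc(O)c(C(C)=O)cc1Oc1ccc(C(C)=O)c(OCOC)c1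
F4 | step 7 | methyl (E)-3-methoxy-4-{3-(methoxymethoxy)-4-[1-(trimethylsilyloxy)ethenyl]phenoxy}but-2-enoate | COC(=O)/C=C(/OC)COc1ccc(C(=C)O[Si](C)(C)C)c(OCOC)c1
F5 | step 10 | 2-(4-hydroxyphenyl)-6-{[2-(4-hydroxyphenyl)-4-oxochroman-7-yl]oxy}-7-methoxychroman-4-one (mixture of stereoisomers) | COc1cc2OC(c3ccc(O)cc3)CC(=O)c2cc1Oc1ccc2C(=O)CC(c3ccc(O)cc3)Oc2c1
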